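**Retrosynthetic overview**
- C4–C5 is cut last: a Pd-catalysed acyl coupling joins a 3-arylmalate half-thioester to a prenylated benzylzinc reagent, followed only by desilylation.
- The two carboxyls of the 3-arylmalic acid are told apart by α-hydroxy-acid-selective methyl esterification; the remaining aryl-bearing carboxyl becomes the thioester.
- Key disconnection C3–aryl: copper-catalysed anti opening of C2-symmetric diethyl (2R,3R)-epoxysuccinate by an aryl Grignard reagent, which breaks the symmetry and sets C2 and C3 in one stereospecific step.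
- The benzyl unit comes from 4-hydroxybenzaldehyde by ortho-C-prenylation, silylation, reduction, chlorination and zinc insertion.
- Rings: none is formed (acyclic target; both benzene rings are bought, the oxirane is only opened).

Assumption: diethyl (2R,3R)-oxirane-2,3-dicarboxylate (the trans-epoxysuccinate derived from natural L-tartrate) and (4-bromophenoxy)triisopropylsilane are bought as catalogue compounds.

**Step 1**
Reactants: 1 diethyl (2R,3R)-oxirane-2,3-dicarboxylate; 2 (4-bromophenoxy)triisopropylsilane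
Product: 4 diethyl (2R,3S)-2-hydroxy-3-{4-[(triisopropylsilyl)oxy]phenyl}butanedioate, via arylmagnesium bromide 3 (not isolated)
Conditions: 2, Mg, THF, 45 °C; then slow addition to 1, CuBr·SMe2 (10 mol%), THF, −45 → −20 °C; cold 1 M HCl
Reagents that add atoms: none
Why: Copper-catalysed SN2 opening of an epoxide by a Grignard reagent: the two oxirane carbons of C2-symmetric 1 are equivalent, so attack at either one anti to the C–O bond gives the same product, breaks the symmetry and fixes both stereocentres at once (C3 by inversion, now S with aryl in place of O; C2 keeps its oxygen and stays R), while the low temperature keeps the aryl nucleophile off the ester carbonyls.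

**Step 2**
Reactants: 4 diethyl (2R,3S)-2-hydroxy-3-{4-[(triisopropylsilyl)oxy]phenyl}butanedioate
Product: 5 (2R,3S)-2-hydroxy-3-{4-[(triisopropylsilyl)oxy]phenyl}butanedioic acid
Conditions: LiOH·H2O (4 equiv), THF/H2O 3:1, 0 °C, 5 h; then 1 M HCl to pH 3
Reagents that add atoms: lithium hydroxide, [Li+].[OH-]
Why: Ester saponification (BAc2) at 0 °C hydrolyses both ethyl esters while the hindered aryl TIPS ether survives, and once each ester is a carboxylate its α-carbon is no longer acidic, so C2 and C3 keep their configuration.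

**Step 3**
Reactants: 5 (2R,3S)-2-hydroxy-3-{4-[(triisopropylsilyl)oxy]phenyl}butanedioic acid
Product: 6 (2S,3R)-3-hydroxy-4-methoxy-4-oxo-2-{4-[(triisopropylsilyl)oxy]phenyl}butanoic acid
Conditions: B(OH)3 (20 mol%), MeOH, rt, 24 h
Reagents that add atoms: methanol, CO
Why: Boric-acid-catalysed chemoselective esterification of α-hydroxy acids: only the carboxyl that can form a five-membered borate chelate with the adjacent hydroxyl is activated, so the methyl ester of the target is installed next to the carbinol and the aryl-bearing carboxyl stays free, with no stereocentre touched.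

**Step 4**
Reactants: 6 (2S,3R)-3-hydroxy-4-methoxy-4-oxo-2-{4-[(triisopropylsilyl)oxy]phenyl}butanoic acid
Product: 7 methyl (2R,3S)-4-(ethylsulfanyl)-2-hydroxy-4-oxo-3-{4-[(triisopropylsilyl)oxy]phenyl}butanoate
Conditions: EtSH (4 equiv), EDC·HCl (1.2 equiv), DMAP (5 mol%), CH2Cl2, −15 → 0 °C
Reagents that add atoms: ethanethiol, CCS
Why: Carbodiimide (Steglich-type) thioesterification: the activated acyl group of the only free carboxyl is taken by the excess thiol far faster than by the hindered secondary hydroxyl, and low temperature with only catalytic DMAP keeps the α-aryl centre from epimerising through a ketene or enol.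

**Step 5**
Reactants: 8 4-hydroxybenzaldehyde; 9 1-bromo-3-methylbut-2-ene
Product: 10 4-hydroxy-3-(3-methylbut-2-en-1-yl)benzaldehyde
Conditions: KOH (1.1 equiv), H2O, rt, 48 h
Reagents that add atoms: none
Why: C-alkylation of an ambident phenoxide in water (ortho-prenylation): hydrogen bonding to the phenoxide oxygen disfavours O-alkylation and the para position is blocked by the formyl group, so the prenyl group enters ortho to the hydroxyl.

**Step 6**
Reactants: 10 4-hydroxy-3-(3-methylbut-2-en-1-yl)benzaldehyde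
Product: 11 4-[(tert-butyldimethylsilyl)oxy]-3-(3-methylbut-2-en-1-yl)benzaldehyde
Conditions: TBSCl (1.2 equiv), imidazole (2 equiv), DMF, rt
Reagents that add atoms: tert-butyldimethylsilyl chloride, CC(C)(C)[Si](C)(C)Cl
Why: Imidazole-promoted O-silylation of the phenol removes the acidic proton before a benzylic organometallic is made.

**Step 7**
Reactants: 11 4-[(tert-butyldimethylsilyl)oxy]-3-(3-methylbut-2-en-1-yl)benzaldehyde
Product: 12 {4-[(tert-butyldimethylsilyl)oxy]-3-(3-methylbut-2-en-1-yl)phenyl}methanol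
Conditions: NaBH4 (0.5 equiv), MeOH/THF, 0 °C, 20 min
Reagents that add atoms: none
Why: Hydride reduction of the aldehyde with NaBH4 gives the benzylic alcohol, the alkene and the aryl silyl ether being inert at 0 °C.

**Step 8**
Reactants: 12 {4-[(tert-butyldimethylsilyl)oxy]-3-(3-methylbut-2-en-1-yl)phenyl}methanol
Product: 13 tert-butyl[4-(chloromethyl)-2-(3-methylbut-2-en-1-yl)phenoxy]dimethylsilane
Conditions: PPh3 (1.2 equiv), NCS (1.2 equiv), THF, 0 °C → rt
Reagents that add atoms: N-chlorosuccinimide, O=C1CCC(=O)N1Cl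
Why: Appel-type chlorination: chloride displaces the alkoxyphosphonium group at the benzylic carbon (SN2) under neutral conditions that spare the prenyl alkene and the silyl ether.

**Step 9**
Reactants: 13 tert-butyl[4-(chloromethyl)-2-(3-methylbut-2-en-1-yl)phenoxy]dimethylsilane; 7 methyl (2R,3S)-4-(ethylsulfanyl)-2-hydroxy-4-oxo-3-{4-[(triisopropylsilyl)oxy]phenyl}butanoate
Product: 15 methyl (2R,3S)-5-{4-[(tert-butyldimethylsilyl)oxy]-3-(3-methylbut-2-en-1-yl)phenyl}-2-hydroxy-4-oxo-3-{4-[(triisopropylsilyl)oxy]phenyl}pentanoate, via benzylzinc chloride 14 (not isolated)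
Conditions: 13 (1.5 equiv), Zn dust, LiCl, THF, 25 °C; then slow addition to 7, PdCl2(PPh3)2 (5 mol%), THF/toluene, 0 °C → rt; aq. NH4Cl
Reagents that add atoms: none
Why: LiCl-assisted zinc insertion into the benzylic chloride followed by Fukuyama coupling (Pd(0) inserts into the acyl–S bond, transmetalation with the benzylzinc, reductive elimination) forms the C4–C5 bond under neutral, non-basic conditions that leave the methyl ester, the free secondary hydroxyl and the base-sensitive α-aryl centre untouched, and no new stereocentre is formed.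

**Step 10**
Reactants: 15 methyl (2R,3S)-5-{4-[(tert-butyldimethylsilyl)oxy]-3-(3-methylbut-2-en-1-yl)phenyl}-2-hydroxy-4-oxo-3-{4-[(triisopropylsilyl)oxy]phenyl}pentanoate
Product: 16 methyl (2R,3S)-2-hydroxy-5-[4-hydroxy-3-(3-methylbut-2-en-1-yl)phenyl]-3-(4-hydroxyphenyl)-4-oxopentanoate
Conditions: TBAF (2.4 equiv), AcOH (2.6 equiv), THF, 0 °C
Reagents that add atoms: none
Why: Fluoride-driven cleavage of both aryl silyl ethers (Si–F bond formation), buffered with acetic acid so that no free phenoxide or basic fluoride can epimerise C3 or trigger retro-aldol cleavage of the β-hydroxy ketone.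

**Compound list**
1 | diethyl (2R,3R)-oxirane-2,3-dicarboxylate | CCOC(=O)[C@@H]1O[C@H]1C(=O)OCC | starting material
2 | (4-bromophenoxy)triisopropylsilane | CC(C)[Si](Oc1ccc(Br)cc1)(C(C)C)C(C)C | starting material
3 | {4-[(triisopropylsilyl)oxy]phenyl}magnesium bromide (formed in the flask) | CC(C)[Si](Oc1ccc([Mg]Br)cc1)(C(C)C)C(C)C | intermediate
4 | diethyl (2R,3S)-2-hydroxy-3-{4-[(triisopropylsilyl)oxy]phenyl}butanedioate | CCOC(=O)[C@H](O)[C@@H](C(=O)OCC)c1ccc(O[Si](C(C)C)(C(C)C)C(C)C)cc1 | intermediate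
5 | (2R,3S)-2-hydroxy-3-{4-[(triisopropylsilyl)oxy]phenyl}butanedioic acid | OC(=O)[C@H](O)[C@@H](C(=O)O)c1ccc(O[Si](C(C)C)(C(C)C)C(C)C)cc1 | intermediate
6 | (2S,3R)-3-hydroxy-4-methoxy-4-oxo-2-{4-[(triisopropylsilyl)oxy]phenyl}butanoic acid | COC(=O)[C@H](O)[C@@H](C(=O)O)c1ccc(O[Si](C(C)C)(C(C)C)C(C)C)cc1 | intermediate
7 | methyl (2R,3S)-4-(ethylsulfanyl)-2-hydroxy-4-oxo-3-{4-[(triisopropylsilyl)oxy]phenyl}butanoate | COC(=O)[C@H](O)[C@@H](C(=O)SCC)c1ccc(O[Si](C(C)C)(C(C)C)C(C)C)cc1 | intermediate
8 | 4-hydroxybenzaldehyde | O=Cc1ccc(O)cc1 | starting material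
9 | 1-bromo-3-methylbut-2-ene (prenyl bromide) | CC(C)=CCBr | starting material
10 | 4-hydroxy-3-(3-methylbut-2-en-1-yl)benzaldehyde | CC(C)=CCc1cc(C=O)ccc1O | intermediate
11 | 4-[(tert-butyldimethylsilyl)oxy]-3-(3-methylbut-2-en-1-yl)benzaldehyde | CC(C)=CCc1cc(C=O)ccc1O[Si](C)(C)C(C)(C)C | intermediate
12 | {4-[(tert-butyldimethylsilyl)oxy]-3-(3-methylbut-2-en-1-yl)phenyl}methanol | CC(C)=CCc1cc(CO)ccc1O[Si](C)(C)C(C)(C)C | intermediate
13 | tert-butyl[4-(chloromethyl)-2-(3-methylbut-2-en-1-yl)phenoxy]dimethylsilane | CC(C)=CCc1cc(CCl)ccc1O[Si](C)(C)C(C)(C)C | intermediate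
14 | {4-[(tert-butyldimethylsilyl)oxy]-3-(3-methylbut-2-en-1-yl)benzyl}zinc chloride (formed in the flask) | CC(C)=CCc1cc(C[Zn]Cl)ccc1O[Si](C)(C)C(C)(C)C | intermediate
15 | methyl (2R,3S)-5-{4-[(tert-butyldimethylsilyl)oxy]-3-(3-methylbut-2-en-1-yl)phenyl}-2-hydroxy-4-oxo-3-{4-[(triisopropylsilyl)oxy]phenyl}pentanoate | COC(=O)[C@H](O)[C@@H](C(=O)Cc1ccc(O[Si](C)(C)C(C)(C)C)c(CC=C(C)C)c1)c1ccc(O[Si](C(C)C)(C(C)C)C(C)C)cc1 | intermediate
16 | methyl (2R,3S)-2-hydroxy-5-[4-hydroxy-3-(3-methylbut-2-en-1-yl)phenyl]-3-(4-hydroxyphenyl)-4-oxopentanoate | COC(=O)[C@H](O)[C@@H](C(=O)Cc1ccc(O)c(CC=C(C)C)c1)c1ccc(O)cc1 | target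

**Totals**
Total step count: 10. Longest linear sequence: 6 steps (1–4, 9, 10; equally 5–8, 9, 10).

**Steps most likely to fail**

Step 1. The aryl Grignard may attack an ester carbonyl or the copper turnover on this electron-poor epoxide may be poor. The fallback sets out from bromide 2 (as Grignard 3) and comes back at 4; it replaces the epoxide by the far more reactive tartrate cyclic sulfate. Diethyl L-tartrate and SOCl2 give diethyl (4R,5R)-1,3,2-dioxathiolane-4,5-dicarboxylate 2-oxide F1, which RuCl3 (cat.)/NaIO4 oxidises to diethyl (4R,5R)-1,3,2-dioxathiolane-4,5-dicarboxylate 2,2-dioxide F2. Grignard 3 with catalytic Li2CuCl4 at −78 °C opens F2 with inversion at one of its two equivalent carbons to give diethyl (2R,3S)-2-(sulfooxy)-3-{4-[(triisopropylsilyl)oxy]phenyl}butanedioate F3. Catalytic H2SO4 with one equivalent of water in THF then hydrolyses the sulfate ester to 4, with the same configuration as in the main route.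

Step 5. Direct C-prenylation competes with O-alkylation and double alkylation, and the yield is usually modest. The fallback sets out from 8 and comes back at 10; it builds the prenyl group by a sigmatropic route. O-Alkylation of 8 with 3-chloro-3-methylbut-1-yne (K2CO3, KI, acetone) gives 4-[(2-methylbut-3-yn-2-yl)oxy]benzaldehyde F4. Lindlar semi-hydrogenation gives 4-[(2-methylbut-3-en-2-yl)oxy]benzaldehyde F5. Heating F5 in xylene at 130 °C brings about the aromatic Claisen rearrangement, which places the linear prenyl group ortho to the phenol and gives 10.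

Step 9. The free secondary hydroxyl of 7 may protonate the benzylzinc reagent, which can also dimerise (Wurtz), and the α-aryl thioester is sensitive. The fallback sets out from 7 and comes back at 16; the union is run on a fully O-protected thioester and finished by one global deprotection. TESCl/imidazole converts 7 into methyl (2R,3S)-4-(ethylsulfanyl)-4-oxo-2-[(triethylsilyl)oxy]-3-{4-[(triisopropylsilyl)oxy]phenyl}butanoate F6. The Pd-catalysed acyl coupling of F6 with 14 gives methyl (2R,3S)-5-{4-[(tert-butyldimethylsilyl)oxy]-3-(3-methylbut-2-en-1-yl)phenyl}-4-oxo-2-[(triethylsilyl)oxy]-3-{4-[(triisopropylsilyl)oxy]phenyl}pentanoate F7. TBAF/AcOH then removes all three silyl groups and gives 16 directly, one step more than the main route.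

**Further compounds**
F1 | step 1 | diethyl (4R,5R)-1,3,2-dioxathiolane-4,5-dicarboxylate 2-oxide | CCOC(=O)[C@@H]1OS(=O)O[C@H]1C(=O)OCC
F2 | step 1 | diethyl (4R,5R)-1,3,2-dioxathiolane-4,5-dicarboxylate 2,2-dioxide | CCOC(=O)[C@@H]1OS(=O)(=O)O[C@H]1C(=O)OCC
F3 | step 1 | diethyl (2R,3S)-2-(sulfooxy)-3-{4-[(triisopropylsilyl)oxy]phenyl}butanedioate | CCOC(=O)[C@H](OS(=O)(=O)O)[C@@H](C(=O)OCC)c1ccc(O[Si](C(C)C)(C(C)C)C(C)C)cc1
F4 | step 5 | 4-[(2-methylbut-3-yn-2-yl)oxy]benzaldehyde | CC(C)(C#C)Oc1ccc(C=O)cc1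
F5 | step 5 | 4-[(2-methylbut-3-en-2-yl)oxy]benzaldehyde | CC(C)(C=C)Oc1ccc(C=O)cc1
F6 | step 9 | methyl (2R,3S)-4-(ethylsulfanyl)-4-oxo-2-[(triethylsilyl)oxy]-3-{4-[(triisopropylsilyl)oxy]phenyl}butanoate | COC(=O)[C@H](O[Si](CC)(CC)CC)[C@@H](C(=O)SCC)c1ccc(O[Si](C(C)C)(C(C)C)C(C)C)cc1
F7 | step 9 | methyl (2R,3S)-5-{4-[(tert-butyldimethylsilyl)oxy]-3-(3-methylbut-2-en-1-yl)phenyl}-4-oxo-2-[(triethylsilyl)oxy]-3-{4-[(triisopropylsilyl)oxy]phenyl}pentanoate | COC(=O)[C@H](O[Si](CC)(CC)CC)[C@@H](C(=O)Cc1ccc(O[Si](C)(C)C(C)(C)C)c(CC=C(C)C)c1)c1ccc(O[Si](C(C)C)(C(C)C)C(C)C)cc1
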